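## The problem

The target is an eremophilane-type sesquiterpenoid ester, numbered here in the eremophilane way: ring A is C1–C5 plus C10, with the ester oxygen on C3 and methyl groups on C4 and C5; ring B is C5–C10, with the isopropylidene on C7, the ketone at C8 and the free carbinol at C9. The rings are trans-fused through the quaternary C5 and the methine C10. Five contiguous stereocentres (C3, C4, C5, C9, C10) must be set, with the C4 and C5 methyls cis and the oxygens on C3 and C9 equatorial. C5 and C10 cannot be corrected once the rings exist, so they must come out of the ring-forming event itself. C4 and C9 lie next to carbonyl carbons (C3 at the ketone stage, C8) and are equatorial, so they are in principle open to equilibration. C3 is set last from a ketone, but the axial C5 methyl blocks the trajectory a hydride would need to give the equatorial oxygen directly. The fragile parts are the α-ketol at C8/C9 beside a cross-conjugated tetrasubstituted enone and the (2E,4E,6E)-trienoate, so the acyl chain should arrive late under neutral conditions and O9 should stay masked to the end. The feature that invites a short solution is the oxygen pattern around the ring fusion. C9 bears oxygen and is flanked by the C8 carbonyl, so it can be traced back to an aldehyde with a neighbouring ketone for two-point binding to a Lewis acid. C4 lies α to oxygenated C3 and can be traced back to an enol carbon. The C5–C10 bond between them is then a trisubstituted alkene that relays charge from C9 to C4.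

## Retrosynthesis

**32 ⇒ 31 ⇒ 24 + 30 (C3–O ester bond).** After formal removal of the silyl group on O9, the ester bond is cut. This separates a robust achiral polyene acid (30) from the core and lets the sensitive chain be attached in the penultimate step. The bond is to be made with inversion (Mitsunobu) from the axial 3S alcohol 24, not with retention from the equatorial alcohol. The reason is that a C3 ketone in this ring system is attacked by hydride from the equatorial direction, because the axial path is blocked by the syn-axial C5 methyl; the alcohol that can be made selectively is therefore the axial one. The forward reaction must be an SN2 displacement at a hindered cyclohexyl carbon without elimination.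

**24 ⇒ 23 (C3 carbinol from ketone).** This is a change of oxidation level only. It puts a carbonyl at C3, which is what turns C4 into an enol carbon for the next cut. The forward step needs a hydride that reduces a saturated ketone beside a hindered enone with high facial selectivity.

**23 ⇒ 22 (C9–C10 and C4–C5, the key cut).** Cutting these two bonds together opens both rings. The four stereocentres of 23 revert to one E-trisubstituted alkene, one Z-enol silane and a prochiral aldehyde in the acyclic, achiral keto aldehyde 22. Annulation-type cuts (for example C4–C5 with C1–C10) would keep one ring and leave the quaternary centre to be built on a preformed carbocycle. The forward reaction needs a chiral Lewis acid that activates only the aldehyde, the alkene (not the enol silane) as first nucleophile, and chair–chair folding.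

**22 ⇒ 21 ⇒ 20 (latent keto aldehyde).** A keto aldehyde beside a fully substituted alkene cannot enolise, but it hydrates readily and cannot be carried through a sequence. It is traced to the 1,2-diol 21 and this to its diacetate 20. The last operations before the key step are then a hydride deacylation and an activated-DMSO oxidation, both compatible with a tert-butyldimethylsilyl enol ether. Acetal or silyl protection of the diol was rejected because removal would need acid or fluoride.

**20 ⇒ 19 ⇒ 18 ⇒ 16 + 17 (enol silane; C3–C4 bond).** The enol silane is traced to vinyl ketone 19 (1,4-hydrosilylation). Enolisation of the corresponding ethyl ketone could not tell C2 from C4, whereas conjugate hydride delivery fixes both the position and, through the s-cis enone, the Z geometry. The vinyl ketone goes back to aldehyde 16 and vinylmagnesium bromide 17.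

**16 ⇒ 15 ⇒ 14 ⇒ 12 (C8–C9 bond).** The aldehyde is unmasked from a dioxolane. The diol is cut at C8–C9 to enal 12 and a hydroxymethyl anion equivalent. One-carbon addition to an aldehyde is preferred to a two-carbon acylation at C7 because it places both oxygens on the right carbons in one operation.

**12 ⇒ 10 ⇒ 9 ⇒ 6 ⇒ 4 + 5 (C6–C7 bond and the E-alkene).** The tetrasubstituted enal is the conjugated isomer of an α-isopropenyl aldehyde. That reveals the γ,δ-unsaturated acid 9, whose C6–C7 bond is the retron of an Ireland–Claisen rearrangement of senecioate ester 6. This cut is preferred to aldol condensation with acetone followed by dehydration (uncertain direction of elimination) and to alkylation with an allylic halide (loss of alkene geometry). The sigmatropic step forms the C6–C7 bond and the E-alkene together and brings the three isopropylidene carbons in with the acyl group.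

**4 ⇒ 1 + 2 (C1–C10 bond).** Grignard addition of the dioxolane-masked three-carbon unit 1 (C1–C3) to methacrolein 2 (C10, C5, its methyl and C6). Both are commodity chemicals and the carbinol centre is erased in the rearrangement.

**30 ⇒ 29 ⇒ 26 + 27; 26 ⇒ 25 (side chain).** The C3–C4 bond of the acid joins two sp2 carbons and is made by coupling a dienyl metal with β-iodoacrylate 27. The dienyl metal with its methyl branch comes from syn-carbometalation of enyne 26, which fixes the 4E geometry; 26 comes from enal 25 by one-carbon homologation. Olefination of a methyl ketone would give E/Z mixtures at the trisubstituted bond.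

## Roads not taken

**Alternative 1:** The cut is C5–C6 in ring B. In the forward sense the potassium alkoxide (KH, 18-crown-6) of the bicyclic vinyl carbinol A1 undergoes anionic oxy-Cope rearrangement and gives, after protonation, the cis-fused ketal ketone A2.
- Merits: every reaction is of a known type; C5 and C10 are set by a sigmatropic shift whose geometry the bicycle enforces; C8 and C9 arrive oxygenated and differentiated. The ring A alkene of A2 should undergo hydroboration anti to the angular methyl, which would set C3 and C4 in one step. That is better than the reduction–inversion pair the chosen plan needs.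
- Weak points: the fusion is cis and must be inverted at C10 through the C9 ketone, without an assured thermodynamic bias beside an angular methyl. The dienone Diels–Alder reaction behind A1 is racemic, and the vinyl group must enter on the alkene face, so absolute configuration needs a resolution or an auxiliary. The C7 isopropylidene and the C9 carbinol remain to be made, and the key step is strongly basic.
- Comparison: length is similar or greater. Against the better C3/C4 control of this road, the chosen plan offers C4, C5, C9 and C10 fixed in one catalytic enantioselective step and a trans fusion obtained directly.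

**Alternative 2:** The cut is C3–C4 in ring A. CrCl2 with catalytic NiCl2 converts the 1-iodovinyl group of keto aldehyde A3 into a vinylchromium species that adds to the tethered aldehyde (Nozaki–Hiyama–Kishi) and gives allylic alcohol A4.
- Merits: the closure is mild, selective for aldehyde over ketone, and reliable for six-membered rings. The exocyclic methylene can then be hydrogenated under hydroxyl direction (for example [Ir(cod)(PCy3)(py)]PF6), placing the C4 methyl trans to O3. This control of C4 is more certain than enol silane geometry.
- Weak points: the hard part is moved into A3, which already holds the quaternary C5 and C10 in the trans relationship and must be made enantiopure by other means. The configuration at C3 formed in the closure is not secured. Ring B arrives with only a C9 ketone, so C8 oxidation, C9 reduction and the C7 isopropylidene remain; divalent chromium is used in excess.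
- Comparison: the route is longer. The chosen plan offers a ring B that leaves the key step in the final oxidation pattern.

**Alternative 3:** The cuts are C4–C5 and C1–C10, ring A as a Diels–Alder adduct. Quinone A5 reacts through its methyl-bearing double bond with silyloxydiene A6 under a chiral oxazaborolidinium triflimide and gives A7.
- Merits: this is the most convergent road: two simple partners, catalytic enantioselective, quaternary C5 made in the first step, and the C3 ketone unveiled regiospecifically. In speed to an enantioenriched decalin it is clearly better than the chosen plan, which needs thirteen steps to reach 22.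
- Weak points: endo addition gives cis fusion and puts the C4 methyl trans to the C5 methyl (as in A7), so C10 and C4 must both be epimerised. With this quinone the orientation depends on which carbonyl the Lewis acid binds. Ring B has the wrong oxidation pattern: the C6 carbonyl must be removed, C9 ketone/C8 enol ether must become C9 carbinol/C8 ketone, and the isopropylidene must be introduced at C7.
- Comparison: the chosen plan is slower to the decalin but offers in return the target's relative configuration at four centres and the finished ring B, so only three steps follow the cyclisation.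

Key step: step 14

**Remarks and assumptions**
- Eremophilane numbering is used for 23, 24, 31 and 32. The C5 descriptor changes from S (23) to R (24, 31, 32) only because CIP priorities change when C3 is reduced.
- Compounds 4–21 are racemic (18 is a diastereomer mixture); all these centres are destroyed before step 14.
- Assumption: 5, 25, 27, (chloromethyl)(isopropoxy)dimethylsilane (source of the Grignard reagent of step 6) and the ligand t-Bu-box, 2,2′-(propane-2,2-diyl)bis[(4S)-4-tert-butyl-4,5-dihydro-1,3-oxazole], are purchased.
- Assumption: the silyl group of 22 is relayed to O9 in the key step, so its product 23 is the O9 silyl ether.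

## Route

Step 1
Reactants: 1 2-(2-bromoethyl)-1,3-dioxolane; 2 methacrolein
Product: 4 5-(1,3-dioxolan-2-yl)-2-methylpent-1-en-3-ol (racemic), via Grignard reagent 3 (not isolated)
Conditions: Mg, THF, 25–30 °C; then 2, −78 → 0 °C; aq. NH4Cl
Reagents that add atoms: none
Why: Grignard 1,2-addition to an enal forms the C1–C10 bond; the reagent is made below 30 °C to avoid its fragmentation, and the racemic carbinol centre is erased in step 3.

Step 2
Reactants: 4 5-(1,3-dioxolan-2-yl)-2-methylpent-1-en-3-ol; 5 3-methylbut-2-enoic acid
Product: 6 5-(1,3-dioxolan-2-yl)-2-methylpent-1-en-3-yl 3-methylbut-2-enoate (racemic)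
Conditions: DCC, DMAP (cat.), CH2Cl2, 0 → 25 °C
Reagents that add atoms: none
Why: Steglich esterification of a secondary allylic alcohol; any migration of the acyl double bond out of conjugation is harmless because both isomers give the same dienolate in step 3.

Step 3
Reactants: 6 5-(1,3-dioxolan-2-yl)-2-methylpent-1-en-3-yl 3-methylbut-2-enoate
Product: 9 (4E)-7-(1,3-dioxolan-2-yl)-4-methyl-2-(prop-1-en-2-yl)hept-4-enoic acid (racemic), via silyl ketene acetal 7 (not isolated), via trimethylsilyl ester 8 (not isolated)
Conditions: LiN(i-Pr)2, THF/DMPU, −78 °C; Me3SiCl; −78 → 25 °C; then H2O/MeOH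
Reagents that add atoms: none
Why: Ireland–Claisen rearrangement of an ester dienolate: γ-deprotonation and O-silylation give 7, which should rearrange through a chair with the dioxolanylethyl chain equatorial, forming the C6–C7 bond and the E-trisubstituted alkene. The α-centre of 9 disappears in step 5.

Step 4
Reactants: 9 (4E)-7-(1,3-dioxolan-2-yl)-4-methyl-2-(prop-1-en-2-yl)hept-4-enoic acid
Product: 10 (4E)-7-(1,3-dioxolan-2-yl)-4-methyl-2-(prop-1-en-2-yl)hept-4-en-1-ol (racemic)
Conditions: LiAlH4, THF, 0 → 25 °C; aq. potassium sodium tartrate
Reagents that add atoms: none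
Why: Hydride reduction of a carboxylic acid to the primary alcohol; the isolated alkenes and the acetal are inert.

Step 5
Reactants: 10 (4E)-7-(1,3-dioxolan-2-yl)-4-methyl-2-(prop-1-en-2-yl)hept-4-en-1-ol
Product: 12 (4E)-7-(1,3-dioxolan-2-yl)-4-methyl-2-(propan-2-ylidene)hept-4-enal, via β,γ-unsaturated aldehyde 11 (not isolated)
Conditions: (COCl)2, DMSO, CH2Cl2, −78 °C; Et3N, −78 → 0 °C; then DBU (0.5 equiv), 25 °C
Reagents that add atoms: none
Why: Swern oxidation followed by base-mediated double-bond migration through the dienolate gives the more stable tetrasubstituted enal, so the isopropylidene is installed without any E/Z question. The methylene between the two alkenes is not acidified by the carbonyl, so the E-alkene should stay in place.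

Step 6
Reactants: 12 (4E)-7-(1,3-dioxolan-2-yl)-4-methyl-2-(propan-2-ylidene)hept-4-enal
Product: 14 (5E)-8-(1,3-dioxolan-2-yl)-5-methyl-3-(propan-2-ylidene)oct-5-ene-1,2-diol (racemic), via β-hydroxysilane 13 (not isolated)
Conditions: (i-PrO)Me2SiCH2MgCl, THF, 0 °C; aq. NH4Cl; then 30% H2O2, KF, KHCO3, THF/MeOH, 25 °C
Reagents that add atoms: (isopropoxydimethylsilyl)methylmagnesium chloride, CC(C)O[Si](C)(C)C[Mg]Cl; hydrogen peroxide, OO
Why: Nucleophilic hydroxymethylation: the silylmethyl Grignard reagent adds 1,2 to the hindered enal (C8–C9 bond) and Tamao oxidation converts C–Si into C–OH, giving the diol that is the latent keto aldehyde. The new carbinol centre is oxidised away in step 13.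

Step 7
Reactants: 14 (5E)-8-(1,3-dioxolan-2-yl)-5-methyl-3-(propan-2-ylidene)oct-5-ene-1,2-diol
Product: 15 (5E)-8-(1,3-dioxolan-2-yl)-5-methyl-3-(propan-2-ylidene)oct-5-ene-1,2-diyl diacetate (racemic)
Conditions: Ac2O, pyridine, DMAP (cat.), CH2Cl2, 25 °C
Reagents that add atoms: acetic anhydride, CC(=O)OC(C)=O
Why: Acylation masks the diol in a form that survives mild acid, a Grignard reagent at −78 °C and the hydrosilylation catalyst, and that can later be removed by hydride without acid or fluoride.

Step 8
Reactants: 15 (5E)-8-(1,3-dioxolan-2-yl)-5-methyl-3-(propan-2-ylidene)oct-5-ene-1,2-diyl diacetate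
Product: 16 (5E)-5-methyl-9-oxo-3-(propan-2-ylidene)non-5-ene-1,2-diyl diacetate (racemic)
Conditions: PPTS, acetone/H2O, 55 °C
Reagents that add atoms: water, O
Why: Acid-catalysed acetal hydrolysis frees the C3 aldehyde; the weak pyridinium acid should leave the allylic acetate and the skipped diene untouched.

Step 9
Reactants: 16 (5E)-5-methyl-9-oxo-3-(propan-2-ylidene)non-5-ene-1,2-diyl diacetate; 17 vinylmagnesium bromide
Product: 18 (5E)-9-hydroxy-5-methyl-3-(propan-2-ylidene)undeca-5,10-diene-1,2-diyl diacetate (diastereomer mixture)
Conditions: 17 (1.1 equiv), THF, −78 °C; aq. NH4Cl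
Reagents that add atoms: none
Why: Grignard addition to the aldehyde, which reacts much faster than the two acetates at −78 °C, forms the C3–C4 bond; both carbinol centres of 18 are oxidised away later.

Step 10
Reactants: 18 (5E)-9-hydroxy-5-methyl-3-(propan-2-ylidene)undeca-5,10-diene-1,2-diyl diacetate
Product: 19 (5E)-5-methyl-9-oxo-3-(propan-2-ylidene)undeca-5,10-diene-1,2-diyl diacetate (racemic)
Conditions: Dess–Martin periodinane, NaHCO3, CH2Cl2, 0 °C
Reagents that add atoms: none
Why: Dess–Martin oxidation of the allylic alcohol to the vinyl ketone under buffered, non-acidic conditions; 19 is used without delay because vinyl ketones polymerise.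

Step 11
Reactants: 19 (5E)-5-methyl-9-oxo-3-(propan-2-ylidene)undeca-5,10-diene-1,2-diyl diacetate
Product: 20 (5E,9Z)-9-[tert-butyl(dimethyl)silyloxy]-5-methyl-3-(propan-2-ylidene)undeca-5,9-diene-1,2-diyl diacetate (racemic)
Conditions: t-BuMe2SiH, RhCl(PPh3)3 (2 mol%), THF, 50 °C
Reagents that add atoms: tert-butyldimethylsilane, CC(C)(C)[SiH](C)C
Why: Rhodium-catalysed 1,4-hydrosilylation of an enone: hydride goes to the terminal carbon of the s-cis vinyl ketone and silicon to oxygen, which should give the enol silane regiospecifically towards C4 and with Z geometry. The tri- and tetrasubstituted alkenes and the acetates should not react.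

Step 12
Reactants: 20 (5E,9Z)-9-[tert-butyl(dimethyl)silyloxy]-5-methyl-3-(propan-2-ylidene)undeca-5,9-diene-1,2-diyl diacetate
Product: 21 (5E,9Z)-9-[tert-butyl(dimethyl)silyloxy]-5-methyl-3-(propan-2-ylidene)undeca-5,9-diene-1,2-diol (racemic)
Conditions: i-Bu2AlH (5 equiv), CH2Cl2, −78 °C; aq. potassium sodium tartrate
Reagents that add atoms: none
Why: Reductive cleavage of both acetates by an aluminium hydride at low temperature, with a neutral work-up; neither acid nor fluoride touches the silyl enol ether.

Step 13
Reactants: 21 (5E,9Z)-9-[tert-butyl(dimethyl)silyloxy]-5-methyl-3-(propan-2-ylidene)undeca-5,9-diene-1,2-diol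
Product: 22 (5E,9Z)-9-[tert-butyl(dimethyl)silyloxy]-5-methyl-2-oxo-3-(propan-2-ylidene)undeca-5,9-dienal
Conditions: (COCl)2, DMSO, CH2Cl2, −78 °C; Et3N, −78 → −20 °C; filtration under argon, used at once
Reagents that add atoms: none
Why: Swern oxidation converts a 1,2-diol into the 1,2-dicarbonyl compound without C–C cleavage; the non-aqueous work-up keeps the keto aldehyde unhydrated. 22 has no hydrogen α to the dicarbonyl unit and therefore cannot enolise.

Step 14
Reactants: 22 (5E,9Z)-9-[tert-butyl(dimethyl)silyloxy]-5-methyl-2-oxo-3-(propan-2-ylidene)undeca-5,9-dienal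
Product: 23 (4R,5S,9S,10R)-9-[tert-butyl(dimethyl)silyloxy]-4,5-dimethyl-7-(propan-2-ylidene)-trans-decalin-3,8-dione
Conditions: [Cu((S,S)-t-Bu-box)](SbF6)2 (20 mol%), 4 Å molecular sieves, CH2Cl2, −78 → −40 °C, slow addition of 22 to 0.005 M
Reagents that add atoms: none
Why: Proposed new method: the divalent copper centre should bind the two adjacent carbonyl oxygens of 22 in its square plane, making the aldehyde carbon C9 the most electrophilic site and holding O9 syn to O8; C10 of the E-alkene then attacks C9 (6-endo with respect to the alkene, Markovnikov, ring B), the developing tertiary cation at C5 is captured by C4 of the Z-enol silane (6-endo with respect to the enol double bond, ring A), and the silyl group is relayed from the C3 silyloxocarbenium ion to the copper alkoxide at O9, which frees the catalyst and leaves O9 protected. The closest known reaction types are aldehyde- and acetal-initiated cation–olefin bicyclisations that end on an enol silane under achiral Lewis acids, and copper bis(oxazoline)-catalysed carbonyl-ene and Mukaiyama aldol reactions of glyoxylates and pyruvates; their combination on an α-keto aldehyde has not been shown. C9 is set by the catalyst: by analogy with glyoxylate-ene reactions of the same complex, the (S,S) ligand should expose the Si face of the bound aldehyde, which corresponds to 9S (the (R,R) ligand would be used if the sense proves opposite). C10 and C5 follow from antiperiplanar addition across the E-alkene in a chair–chair array (trans fusion, C5 methyl axial), with the chelate keeping the C9–O bond equatorial; C4 follows from the Z geometry of the enol silane, which places its methyl equatorial and cis to the C5 methyl. The step needs the alkene, not the more nucleophilic enol silane, to attack C9 first: the alkene reaches C9 through a six-membered chair whereas the enol silane would have to close a ten-membered ring, and slow addition at high dilution should suppress the bimolecular aldol reaction. The tetrasubstituted C7 alkene is conjugated to the bound dicarbonyl unit and is too electron-poor to compete as a nucleophile.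

Step 15
Reactants: 23 (4R,5S,9S,10R)-9-[tert-butyl(dimethyl)silyloxy]-4,5-dimethyl-7-(propan-2-ylidene)-trans-decalin-3,8-dione
Product: 24 (3S,4R,5R,9S,10R)-9-[tert-butyl(dimethyl)silyloxy]-3-hydroxy-4,5-dimethyl-7-(propan-2-ylidene)-trans-decalin-8-one (3-OH axial, cis to both methyls)
Conditions: LiBH(s-Bu)3 (1.1 equiv), THF, −78 °C; aq. NH4Cl
Reagents that add atoms: none
Why: Bulky trialkylborohydride reduction: hydride should reach the C3 ketone from the equatorial direction, away from the axial C5 methyl, giving the axial 3S alcohol. The conjugated C8 ketone, flanked by the isopropylidene and the silyloxy group, should not be reduced at −78 °C.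

Step 16
Reactants: 25 (2E)-oct-2-enal
Product: 26 (3E)-non-3-en-1-yne
Conditions: dimethyl (1-diazo-2-oxopropyl)phosphonate, K2CO3, MeOH, 0 → 25 °C
Reagents that add atoms: dimethyl (1-diazo-2-oxopropyl)phosphonate, COP(=O)(OC)C(=[N+]=[N-])C(C)=O
Why: Seyferth–Gilbert homologation in its Ohira–Bestmann form converts the aldehyde into the terminal alkyne under mild base; the E-alkene is not involved.

Step 17
Reactants: 26 (3E)-non-3-en-1-yne; 27 ethyl (2E)-3-iodoprop-2-enoate
Product: 29 ethyl (2E,4E,6E)-5-methyldodeca-2,4,6-trienoate, via dienylalane 28 (not isolated)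
Conditions: Me3Al, Cp2ZrCl2 (0.25 equiv), CH2Cl2, 0 → 25 °C; then 27, Pd(PPh3)4 (5 mol%), ZnCl2 (cat.), THF, 25 °C
Reagents that add atoms: trimethylaluminium, C[Al](C)C
Why: Zirconium-catalysed syn-methylalumination of the terminal alkyne puts the methyl on the internal carbon and fixes the 4E geometry; Negishi coupling of the alkenyl metal with the E-iodoacrylate proceeds with retention at both partners.

Step 18
Reactants: 29 ethyl (2E,4E,6E)-5-methyldodeca-2,4,6-trienoate
Product: 30 (2E,4E,6E)-5-methyldodeca-2,4,6-trienoic acid
Conditions: LiOH, THF/MeOH/H2O, 25 °C; then 1 M HCl to pH 3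
Reagents that add atoms: lithium hydroxide, [Li+].[OH-]
Why: Saponification of an ethyl ester; the all-E trienoate is the thermodynamically preferred geometry and should not change.

Step 19
Reactants: 24 (3S,4R,5R,9S,10R)-9-[tert-butyl(dimethyl)silyloxy]-3-hydroxy-4,5-dimethyl-7-(propan-2-ylidene)-trans-decalin-8-one; 30 (2E,4E,6E)-5-methyldodeca-2,4,6-trienoic acid
Product: 31 (3R,4R,5R,9S,10R)-9-[tert-butyl(dimethyl)silyloxy]-4,5-dimethyl-8-oxo-7-(propan-2-ylidene)-trans-decalin-3-yl (2E,4E,6E)-5-methyldodeca-2,4,6-trienoate
Conditions: PPh3, DIAD, toluene, 0 → 25 °C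
Reagents that add atoms: none
Why: Mitsunobu esterification: the carboxylate of 30 displaces the activated axial oxygen at C3 with inversion (SN2), which sets the equatorial 3R ester. O9 is silylated and cannot compete.

Step 20
Reactants: 31 (3R,4R,5R,9S,10R)-9-[tert-butyl(dimethyl)silyloxy]-4,5-dimethyl-8-oxo-7-(propan-2-ylidene)-trans-decalin-3-yl (2E,4E,6E)-5-methyldodeca-2,4,6-trienoate
Product: 32 (3R,4R,5R,9S,10R)-9-hydroxy-4,5-dimethyl-8-oxo-7-(propan-2-ylidene)-trans-decalin-3-yl (2E,4E,6E)-5-methyldodeca-2,4,6-trienoate
Conditions: HF·pyridine, pyridine, THF, 0 → 25 °C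
Reagents that add atoms: none
Why: Fluoride-mediated cleavage of the silyl ether under buffered conditions that should leave the trienoate ester, the enone and the α-ketol unchanged.

## Compound list

1 | 2-(2-bromoethyl)-1,3-dioxolane | BrCCC1OCCO1 | starting material
2 | methacrolein (2-methylprop-2-enal) | CC(=C)C=O | starting material
3 | [2-(1,3-dioxolan-2-yl)ethyl]magnesium bromide | Br[Mg]CCC1OCCO1 | intermediate (not isolated)
4 | 5-(1,3-dioxolan-2-yl)-2-methylpent-1-en-3-ol (racemic) | CC(=C)C(O)CCC1OCCO1 | intermediate
5 | 3-methylbut-2-enoic acid | CC(C)=CC(=O)O | starting material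
6 | 5-(1,3-dioxolan-2-yl)-2-methylpent-1-en-3-yl 3-methylbut-2-enoate (racemic) | CC(C)=CC(=O)OC(CCC1OCCO1)C(C)=C | intermediate
7 | 1-{[5-(1,3-dioxolan-2-yl)-2-methylpent-1-en-3-yl]oxy}-3-methyl-1-(trimethylsilyloxy)buta-1,3-diene (silyl ketene acetal) | C=C(C)C=C(O[Si](C)(C)C)OC(CCC1OCCO1)C(C)=C | intermediate (not isolated)
8 | trimethylsilyl (4E)-7-(1,3-dioxolan-2-yl)-4-methyl-2-(prop-1-en-2-yl)hept-4-enoate | C[Si](C)(C)OC(=O)C(C(C)=C)C/C(C)=C/CCC1OCCO1 | intermediate (not isolated)
9 | (4E)-7-(1,3-dioxolan-2-yl)-4-methyl-2-(prop-1-en-2-yl)hept-4-enoic acid (racemic) | OC(=O)C(C(C)=C)C/C(C)=C/CCC1OCCO1 | intermediate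
10 | (4E)-7-(1,3-dioxolan-2-yl)-4-methyl-2-(prop-1-en-2-yl)hept-4-en-1-ol (racemic) | OCC(C(C)=C)C/C(C)=C/CCC1OCCO1 | intermediate
11 | (4E)-7-(1,3-dioxolan-2-yl)-4-methyl-2-(prop-1-en-2-yl)hept-4-enal | O=CC(C(C)=C)C/C(C)=C/CCC1OCCO1 | intermediate (not isolated)
12 | (4E)-7-(1,3-dioxolan-2-yl)-4-methyl-2-(propan-2-ylidene)hept-4-enal | O=CC(=C(C)C)C/C(C)=C/CCC1OCCO1 | intermediate
13 | (5E)-8-(1,3-dioxolan-2-yl)-1-[dimethyl(propan-2-yloxy)silyl]-5-methyl-3-(propan-2-ylidene)oct-5-en-2-ol | CC(C)O[Si](C)(C)CC(O)C(=C(C)C)C/C(C)=C/CCC1OCCO1 | intermediate (not isolated)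
14 | (5E)-8-(1,3-dioxolan-2-yl)-5-methyl-3-(propan-2-ylidene)oct-5-ene-1,2-diol (racemic) | OCC(O)C(=C(C)C)C/C(C)=C/CCC1OCCO1 | intermediate
15 | (5E)-8-(1,3-dioxolan-2-yl)-5-methyl-3-(propan-2-ylidene)oct-5-ene-1,2-diyl diacetate (racemic) | CC(=O)OCC(OC(C)=O)C(=C(C)C)C/C(C)=C/CCC1OCCO1 | intermediate
16 | (5E)-5-methyl-9-oxo-3-(propan-2-ylidene)non-5-ene-1,2-diyl diacetate (racemic) | CC(=O)OCC(OC(C)=O)C(=C(C)C)C/C(C)=C/CCC=O | intermediate
17 | vinylmagnesium bromide | C=C[Mg]Br | starting material
18 | (5E)-9-hydroxy-5-methyl-3-(propan-2-ylidene)undeca-5,10-diene-1,2-diyl diacetate (diastereomer mixture) | CC(=O)OCC(OC(C)=O)C(=C(C)C)C/C(C)=C/CCC(O)C=C | intermediate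
19 | (5E)-5-methyl-9-oxo-3-(propan-2-ylidene)undeca-5,10-diene-1,2-diyl diacetate (racemic) | CC(=O)OCC(OC(C)=O)C(=C(C)C)C/C(C)=C/CCC(=O)C=C | intermediate
20 | (5E,9Z)-9-[tert-butyl(dimethyl)silyloxy]-5-methyl-3-(propan-2-ylidene)undeca-5,9-diene-1,2-diyl diacetate (racemic) | CC(=O)OCC(OC(C)=O)C(=C(C)C)C/C(C)=C/CC/C(=C/C)O[Si](C)(C)C(C)(C)C | intermediate
21 | (5E,9Z)-9-[tert-butyl(dimethyl)silyloxy]-5-methyl-3-(propan-2-ylidene)undeca-5,9-diene-1,2-diol (racemic) | OCC(O)C(=C(C)C)C/C(C)=C/CC/C(=C/C)O[Si](C)(C)C(C)(C)C | intermediate
22 | (5E,9Z)-9-[tert-butyl(dimethyl)silyloxy]-5-methyl-2-oxo-3-(propan-2-ylidene)undeca-5,9-dienal | O=CC(=O)C(=C(C)C)C/C(C)=C/CC/C(=C/C)O[Si](C)(C)C(C)(C)C | intermediate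
23 | (4R,5S,9S,10R)-9-[tert-butyl(dimethyl)silyloxy]-4,5-dimethyl-7-(propan-2-ylidene)-trans-decalin-3,8-dione (eremophilane numbering) | O=C1CC[C@H]2[C@H](O[Si](C)(C)C(C)(C)C)C(=O)C(=C(C)C)C[C@]2(C)[C@H]1C | intermediate
24 | (3S,4R,5R,9S,10R)-9-[tert-butyl(dimethyl)silyloxy]-3-hydroxy-4,5-dimethyl-7-(propan-2-ylidene)-trans-decalin-8-one (axial 3-OH; eremophilane numbering) | O[C@H]1CC[C@H]2[C@H](O[Si](C)(C)C(C)(C)C)C(=O)C(=C(C)C)C[C@]2(C)[C@H]1C | intermediate
25 | (2E)-oct-2-enal | CCCCC/C=C/C=O | starting material
26 | (3E)-non-3-en-1-yne | CCCCC/C=C/C#C | intermediate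
27 | ethyl (2E)-3-iodoprop-2-enoate | CCOC(=O)/C=C/I | starting material
28 | dimethyl[(1E,3E)-2-methylnona-1,3-dien-1-yl]alane | CCCCC/C=C/C(C)=C/[Al](C)C | intermediate (not isolated)
29 | ethyl (2E,4E,6E)-5-methyldodeca-2,4,6-trienoate | CCCCC/C=C/C(C)=C/C=C/C(=O)OCC | intermediate
30 | (2E,4E,6E)-5-methyldodeca-2,4,6-trienoic acid | CCCCC/C=C/C(C)=C/C=C/C(=O)O | intermediate
31 | (3R,4R,5R,9S,10R)-9-[tert-butyl(dimethyl)silyloxy]-4,5-dimethyl-8-oxo-7-(propan-2-ylidene)-trans-decalin-3-yl (2E,4E,6E)-5-methyldodeca-2,4,6-trienoate | CCCCC/C=C/C(C)=C/C=C/C(=O)O[C@@H]1CC[C@H]2[C@H](O[Si](C)(C)C(C)(C)C)C(=O)C(=C(C)C)C[C@]2(C)[C@H]1C | intermediate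
32 | (3R,4R,5R,9S,10R)-9-hydroxy-4,5-dimethyl-8-oxo-7-(propan-2-ylidene)-trans-decalin-3-yl (2E,4E,6E)-5-methyldodeca-2,4,6-trienoate (CNP0211657.1) | CCCCC/C=C/C(C)=C/C=C/C(=O)O[C@@H]1CC[C@H]2[C@H](O)C(=O)C(=C(C)C)C[C@]2(C)[C@H]1C | target

## Step count and least certain steps

Total: 20 steps. Longest linear sequence: 17 steps (steps 1–15, 19, 20). The acid 30 takes three steps (16–18).

**Step 14 (key step).**
- What may go wrong: the cation at C5 may be quenched by proton loss (carbonyl-ene pathway) before C4 arrives; the enol silane of one molecule may add to the bound keto aldehyde of another; facial discrimination may be weaker than with small glyoxylates; relay of silicon to O9 may be slow, so that the catalyst is not released.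
- Fallback with known chemistry, setting out from 22: catalytic t-BuMe2SiOTf (10 mol%, CH2Cl2, −78 °C) promotes the established aldehyde-initiated cation–olefin cyclisation onto an enol silane with silyl transfer. It should give 23 as the racemate with its enantiomer, (4S,5R,9R,10S)-9-[tert-butyl(dimethyl)silyloxy]-4,5-dimethyl-7-(propan-2-ylidene)-trans-decalin-3,8-dione F1. Chromatography on a chiral stationary phase then returns the route to 23.
- Where relay of silicon is incomplete in either version, aqueous work-up would give (4R,5S,9S,10R)-9-hydroxy-4,5-dimethyl-7-(propan-2-ylidene)-trans-decalin-3,8-dione F2, which t-BuMe2SiOTf/2,6-lutidine converts into 23.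

**Step 3.**
- What may go wrong: deprotonation at the γ-position may be incomplete, the dienolate may be silylated on carbon, or the chair preference that sets the E-alkene may be lower than for simple ester enolates.
- Fallback, setting out from 4 and rejoining at 12 (it also bypasses step 5). Johnson–Claisen rearrangement (triethyl orthoacetate, cat. propionic acid, 140 °C) gives ethyl (4E)-7-(1,3-dioxolan-2-yl)-4-methylhept-4-enoate F3. C-Acetylation of its lithium enolate with N-methoxy-N-methylacetamide gives ethyl (4E)-2-acetyl-7-(1,3-dioxolan-2-yl)-4-methylhept-4-enoate F4. NaH and PhNTf2 give the enol triflate ethyl (4E)-7-(1,3-dioxolan-2-yl)-4-methyl-2-{1-[(trifluoromethanesulfonyl)oxy]ethylidene}hept-4-enoate F5. MeMgBr with catalytic Fe(acac)3 replaces triflate by methyl and gives ethyl (4E)-7-(1,3-dioxolan-2-yl)-4-methyl-2-(propan-2-ylidene)hept-4-enoate F6. i-Bu2AlH gives (4E)-7-(1,3-dioxolan-2-yl)-4-methyl-2-(propan-2-ylidene)hept-4-en-1-ol F7, and MnO2 oxidises this allylic alcohol to 12.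

**Step 11.**
- What may go wrong: the bulky silane may add slowly, leaving room for 1,2-hydrosilylation or polymerisation of the vinyl ketone, and Z/E control may erode. Equilibration at C4 after cyclisation would favour the equatorial methyl only modestly, so geometry control here is the main safeguard.
- Fallback, setting out from 19: stoichiometric conjugate reduction with LiBH(s-Bu)3 (1.0 equiv, THF, −78 °C), which converts s-cis enones regiospecifically into Z-enolates, gives lithium (2Z,6E)-10,11-bis(acetyloxy)-7-methyl-9-(propan-2-ylidene)undeca-2,6-dien-3-olate F8. O-Silylation with t-BuMe2SiCl returns the route to 20.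

**Step 13.**
- What may go wrong: protonolysis of the enol silane before the amine is added, over-oxidation, or hydration and oligomerisation of the keto aldehyde during handling.
- Fallback, setting out from 21: MnO2 in CH2Cl2 oxidises only the secondary allylic hydroxyl and gives (5E,9Z)-9-[tert-butyl(dimethyl)silyloxy]-1-hydroxy-5-methyl-3-(propan-2-ylidene)undeca-5,9-dien-2-one F9. Dess–Martin periodinane buffered with pyridine then oxidises the primary α-ketol and returns the route to 22.

**Step 19.**
- What may go wrong: the activated axial oxygen has antiperiplanar hydrogens on C2 and C4, so E2 elimination may compete with substitution, and activation of the hindered alcohol (syn-axial to the C5 methyl) may be slow.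
- Fallback, setting out from 24: Al(O-i-Pr)3 with a little acetone in i-PrOH/toluene at 80 °C (Meerwein–Ponndorf–Verley/Oppenauer equilibration through ketone 23) should convert the axial alcohol into the more stable equatorial epimer, (3R,4R,5R,9S,10R)-9-[tert-butyl(dimethyl)silyloxy]-3-hydroxy-4,5-dimethyl-7-(propan-2-ylidene)-trans-decalin-8-one F10. Yamaguchi esterification with 30 (2,4,6-trichlorobenzoyl chloride, Et3N, DMAP, toluene), which retains configuration, returns the route to 31.

## Further compounds

F1 | step 14 | (4S,5R,9R,10S)-9-[tert-butyl(dimethyl)silyloxy]-4,5-dimethyl-7-(propan-2-ylidene)-trans-decalin-3,8-dione (enantiomer of 23) | O=C1CC[C@@H]2[C@@H](O[Si](C)(C)C(C)(C)C)C(=O)C(=C(C)C)C[C@@]2(C)[C@@H]1C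
F2 | step 14 | (4R,5S,9S,10R)-9-hydroxy-4,5-dimethyl-7-(propan-2-ylidene)-trans-decalin-3,8-dione | O=C1CC[C@H]2[C@H](O)C(=O)C(=C(C)C)C[C@]2(C)[C@H]1C
F3 | step 3 | ethyl (4E)-7-(1,3-dioxolan-2-yl)-4-methylhept-4-enoate | CCOC(=O)CC/C(C)=C/CCC1OCCO1
F4 | step 3 | ethyl (4E)-2-acetyl-7-(1,3-dioxolan-2-yl)-4-methylhept-4-enoate (racemic) | CCOC(=O)C(C(C)=O)C/C(C)=C/CCC1OCCO1
F5 | step 3 | ethyl (4E)-7-(1,3-dioxolan-2-yl)-4-methyl-2-{1-[(trifluoromethanesulfonyl)oxy]ethylidene}hept-4-enoate (either geometry at the enol triflate) | CCOC(=O)C(=C(C)OS(=O)(=O)C(F)(F)F)C/C(C)=C/CCC1OCCO1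
F6 | step 3 | ethyl (4E)-7-(1,3-dioxolan-2-yl)-4-methyl-2-(propan-2-ylidene)hept-4-enoate | CCOC(=O)C(=C(C)C)C/C(C)=C/CCC1OCCO1
F7 | step 3 | (4E)-7-(1,3-dioxolan-2-yl)-4-methyl-2-(propan-2-ylidene)hept-4-en-1-ol | OCC(=C(C)C)C/C(C)=C/CCC1OCCO1
F8 | step 11 | lithium (2Z,6E)-10,11-bis(acetyloxy)-7-methyl-9-(propan-2-ylidene)undeca-2,6-dien-3-olate | [Li+].CC(=O)OCC(OC(C)=O)C(=C(C)C)C/C(C)=C/CC/C([O-])=C/C
F9 | step 13 | (5E,9Z)-9-[tert-butyl(dimethyl)silyloxy]-1-hydroxy-5-methyl-3-(propan-2-ylidene)undeca-5,9-dien-2-one | OCC(=O)C(=C(C)C)C/C(C)=C/CC/C(=C/C)O[Si](C)(C)C(C)(C)C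
F10 | step 19 | (3R,4R,5R,9S,10R)-9-[tert-butyl(dimethyl)silyloxy]-3-hydroxy-4,5-dimethyl-7-(propan-2-ylidene)-trans-decalin-8-one (equatorial 3-OH) | O[C@@H]1CC[C@H]2[C@H](O[Si](C)(C)C(C)(C)C)C(=O)C(=C(C)C)C[C@]2(C)[C@H]1C
A1 | alternative 1 | 2-ethenyl-3,3-dimethoxy-5,6-dimethylbicyclo[2.2.2]oct-5-en-2-ol (vinyl on the side of the C5=C6 bridge) | C=C[C@]1(O)C(OC)(OC)[C@H]2CC[C@@H]1C(C)=C2C
A2 | alternative 1 | cis-fused 9,9-dimethoxy-4,5-dimethyloctal-3-en-8-one (eremophilane numbering) | CC1=CCC[C@@H]2C(OC)(OC)C(=O)CC[C@]12C
A3 | alternative 2 | 3-[2-(1-iodoethenyl)-2-methyl-6-oxocyclohexyl]propanal (propanal chain cis to the ring methyl) | O=CCC[C@H]1C(=O)CCC[C@]1(C)C(I)=C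
A4 | alternative 2 | trans-fused 3-hydroxy-5-methyl-4-methylidenedecalin-9-one (eremophilane numbering) | O[C@@H]1CC[C@H]2C(=O)CCC[C@]2(C)C1=C
A5 | alternative 3 | 2-methoxy-5-methylcyclohexa-2,5-diene-1,4-dione | COC1=CC(=O)C(C)=CC1=O
A6 | alternative 3 | (3Z)-3-[tert-butyl(dimethyl)silyloxy]penta-1,3-diene | C=C/C(=C/C)O[Si](C)(C)C(C)(C)C
A7 | alternative 3 | cis-fused 3-[tert-butyl(dimethyl)silyloxy]-8-methoxy-4,5-dimethyloctal-2,7-diene-6,9-dione (eremophilane numbering) | CC(C)(C)[Si](C)(C)OC1=CC[C@@H]2C(=O)C(OC)=CC(=O)[C@]2(C)[C@@H]1C
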